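**Plan**

1. Retrosynthetic cuts: first the C3 hydroxymethyl group is taken back to an N-acyl (2S)-bornane-10,2-sultam. Then O1–C2 and C3–C3a of the dihydrofuran ring are cut together, leaving methyl dihydroferulate and an N-sinapoyl sultam. Last, the imide N–C(O) bond is cut to sinapic acid and the sultam.
2. Forward order: sinapic acid is O-acetylated, attached to the sultam and deacetylated (steps 1 to 3). In step 4 a peroxidase-catalysed oxidative cross-coupling with methyl dihydroferulate joins the chain and closes the dihydrofuran ring, the only ring the route forms. Step 5 cleaves the auxiliary reductively to the CH2OH group.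
3. Enabling feature: the free 4-OH of the syringyl ring is para to the benzylic carbon C2 and conjugated through it to C3. Its one-electron oxidation puts radical character on the future C3, and after C–C coupling it leaves a p-quinone methide that is electrophilic at the future C2. O1 is the phenolic oxygen of the guaiacyl ring, whose one free ortho carbon (future C3a) carries the matching radical character.
4. Stereochemistry: C3 comes from face selection by the sultam in the radical C–C bond formation, and C2 from the trans-selective ring closure relative to C3. The minor trans-diastereomer is removed while the auxiliary is still attached, and no later step touches C2 or C3.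

Key step: step 4

Assumption: the sense of induction is taken from the accepted model for α-carbonyl radicals and non-chelated enoyl derivatives of bornane-10,2-sultam (C=O anti to SO2, bond formation anti to the pseudo-axial sulfonyl oxygen), which predicts the (3S) acyl centre from the (2S)-sultam; if experiment showed the opposite sense, the equally available (2R)-sultam would be used with no other change.

**Route**

Step 1
Reactants: 1 sinapic acid [(E)-3-(4-hydroxy-3,5-dimethoxyphenyl)prop-2-enoic acid]
Product: 3 (E)-3-(4-acetoxy-3,5-dimethoxyphenyl)prop-2-enoic acid (4-O-acetylsinapic acid), via acetic 4-O-acetylsinapic anhydride 2 (not isolated)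
Conditions: Ac2O (3 equiv), pyridine, 20 °C; then H2O/THF, 1 M HCl
Reagents that add atoms: acetic anhydride, CC(=O)OC(C)=O
Why: Pyridine-mediated O-acetylation of the phenol masks the only group that would interfere with acid chloride formation, and the mixed anhydride 2 formed at the carboxyl group is hydrolysed back to the acid on aqueous work-up.

Step 2
Reactants: 3 4-O-acetylsinapic acid; 4 (2S)-bornane-10,2-sultam [(1R)-(+)-2,10-camphorsultam]
Product: 7 N-[(E)-3-(4-acetoxy-3,5-dimethoxyphenyl)prop-2-enoyl]-(2S)-bornane-10,2-sultam, via 4-O-acetylsinapoyl chloride 5 (not isolated), via sultam sodium salt 6 (not isolated)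
Conditions: 3, (COCl)2, cat. DMF, CH2Cl2, 0 to 20 °C, evaporation; 4, NaH, toluene/THF, 0 °C; 6 added to 5 in toluene, −10 to 20 °C
Reagents that add atoms: none
Why: Acid chloride formation under Vilsmeier catalysis followed by N-acylation of the sodium sulfonamide is the standard attachment of this auxiliary, and adding 6 to 5 at low temperature keeps the anion away from the far less electrophilic aryl acetate while the E-alkene is untouched.

Step 3
Reactants: 7 N-(4-O-acetylsinapoyl)-(2S)-bornane-10,2-sultam
Product: 8 N-[(E)-3-(4-hydroxy-3,5-dimethoxyphenyl)prop-2-enoyl]-(2S)-bornane-10,2-sultam (N-sinapoyl sultam)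
Conditions: pyrrolidine (2 equiv), CH2Cl2, 0 °C
Reagents that add atoms: none
Why: Aminolysis of the activated aryl acetate by pyrrolidine is much faster than attack on the hindered, conjugated imide carbonyl or conjugate addition to the electron-rich cinnamoyl unit, so the phenol needed for one-electron oxidation should be set free selectively.

Step 4
Reactants: 8 N-sinapoyl-(2S)-bornane-10,2-sultam; 9 methyl 3-(4-hydroxy-3-methoxyphenyl)propanoate (methyl dihydroferulate)
Product: 14 methyl 3-[(2S,3S)-3-{[(2S)-bornane-10,2-sultam-N-yl]carbonyl}-2-(4-hydroxy-3,5-dimethoxyphenyl)-7-methoxy-2,3-dihydro-1-benzofuran-5-yl]propanoate, via sinapoyl sultam phenoxyl radical 10 (not isolated), via dihydroferulate phenoxyl radical 11 (not isolated), via dienone–quinone methide adduct 12 (not isolated), via phenol–quinone methide 13 (not isolated)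
Conditions: horseradish peroxidase (a heme peroxidase, EC 1.11.1.7; cat.), H2O2 (1.5 equiv, syringe pump), 9 (4 equiv), 8 added slowly in acetone, acetone/aq NaOAc–AcOH buffer pH 5, 20 °C; chromatography
Reagents that add atoms: none
Why: The peroxidase takes one electron from each phenol to give the phenoxyl radicals 10 and 11, whose spin density at the side-chain carbon α to the imide (C8 of the sinapoyl unit) and at the free ring carbon ortho to the guaiacyl oxygen lets these two carbons, both nucleophilic in the parent phenols, combine to the later C3–C3a bond (12), after which tautomerisation restores the guaiacyl phenol (13) and its oxygen adds to the benzylic carbon of the p-quinone methide to form O1–C2 with rearomatisation of the syringyl ring. The closest known reaction type is the peroxidase- or Ag2O-mediated 8–5 dehydrodimerisation of ferulic esters and amides (camphorsultam amides included) to 2-aryl-2,3-dihydrobenzofurans, run here as a cross-coupling of a syringyl with a guaiacyl unit as in lignin model chemistry. The dihydrofuran ring closes by a 5-exo-trig oxa-conjugate (1,6-) addition onto the exocyclic C=C bond of the quinone methide. C3 is controlled by the auxiliary, since in the rotamer with C=O anti to SO2 and the C8–C7 bond s-cis to C=O the pseudo-axial sulfonyl oxygen covers one face of C8 and radical 11 should bond on the open face to give the (3S) acyl centre, and C2 is controlled by C3, the phenol adding so that the aryl group and the acyl sultam come out trans, which gives (2S). The step needs cross- over homo-coupling and C–C over C–O coupling: both ring carbons ortho to the syringyl oxygen carry OMe so that 10 can bond at carbon only through C8, 11 has no conjugated side chain and a single free ortho carbon, only the C8–C5 adduct can rearomatise and cyclise, and slow addition of 8 and H2O2 to an excess of 9 keeps 10 dilute against 8–8 homo-coupling. The minor trans-diastereomer, the dimers of 9 and excess 9 should be removable by chromatography at this stage because the auxiliary is still attached.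

Step 5
Reactants: 14 the (2S,3S)-acyl sultam
Product: 16 methyl 3-[(2S,3R)-2-(4-hydroxy-3,5-dimethoxyphenyl)-3-(hydroxymethyl)-7-methoxy-2,3-dihydro-1-benzofuran-5-yl]propanoate (CNP0362206.1), via 3-formyl dihydrobenzofuran 15 (not isolated)
Conditions: LiBH4 (2.2 equiv), THF, −10 to 0 °C; sat. aq NH4Cl
Reagents that add atoms: none
Why: In this reductive cleavage of an N-acyl sultam the sulfonyl-activated imide carbonyl should be reduced far faster than the unactivated methyl ester at 0 °C, the aldehyde 15 released from the tetrahedral intermediate is reduced at once so that C3 keeps its configuration (its descriptor changes from S to R only because the CIP priorities change), and the sultam 4 is recovered.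

**Compound list**

1 | sinapic acid, (E)-3-(4-hydroxy-3,5-dimethoxyphenyl)prop-2-enoic acid | OC(=O)/C=C/c1cc(OC)c(O)c(OC)c1 | starting material
2 | acetic (E)-3-(4-acetoxy-3,5-dimethoxyphenyl)prop-2-enoic anhydride (formed in the flask) | CC(=O)OC(=O)/C=C/c1cc(OC)c(OC(C)=O)c(OC)c1 | intermediate
3 | (E)-3-(4-acetoxy-3,5-dimethoxyphenyl)prop-2-enoic acid | OC(=O)/C=C/c1cc(OC)c(OC(C)=O)c(OC)c1 | intermediate
4 | (2S)-bornane-10,2-sultam, (1R)-(+)-2,10-camphorsultam, (3aR,6S,7aS)-8,8-dimethylhexahydro-3H-3a,6-methano-2,1-benzisothiazole 2,2-dioxide | CC1(C)[C@H]2CC[C@@]13CS(=O)(=O)N[C@H]3C2 | starting material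
5 | (E)-3-(4-acetoxy-3,5-dimethoxyphenyl)prop-2-enoyl chloride (formed in the flask) | ClC(=O)/C=C/c1cc(OC)c(OC(C)=O)c(OC)c1 | intermediate
6 | sodium salt of 4, N-sodio sultam (formed in the flask) | CC1(C)[C@H]2CC[C@@]13CS(=O)(=O)[N-][C@H]3C2.[Na+] | intermediate
7 | N-[(E)-3-(4-acetoxy-3,5-dimethoxyphenyl)prop-2-enoyl]-(2S)-bornane-10,2-sultam | CC1(C)[C@H]2CC[C@@]13CS(=O)(=O)N(C(=O)/C=C/c4cc(OC)c(OC(C)=O)c(OC)c4)[C@H]3C2 | intermediate
8 | N-[(E)-3-(4-hydroxy-3,5-dimethoxyphenyl)prop-2-enoyl]-(2S)-bornane-10,2-sultam | CC1(C)[C@H]2CC[C@@]13CS(=O)(=O)N(C(=O)/C=C/c4cc(OC)c(O)c(OC)c4)[C@H]3C2 | intermediate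
9 | methyl 3-(4-hydroxy-3-methoxyphenyl)propanoate (methyl dihydroferulate) | COC(=O)CCc1ccc(O)c(OC)c1 | starting material
10 | phenoxyl radical of 8 (formed in the flask) | CC1(C)[C@H]2CC[C@@]13CS(=O)(=O)N(C(=O)/C=C/c4cc(OC)c([O])c(OC)c4)[C@H]3C2 | intermediate
11 | phenoxyl radical of 9 (formed in the flask) | COC(=O)CCc1ccc([O])c(OC)c1 | intermediate
12 | N-[(2R)-2-[3-methoxy-5-(3-methoxy-3-oxopropyl)-2-oxocyclohexa-3,5-dien-1-yl]-3-(3,5-dimethoxy-4-oxocyclohexa-2,5-dien-1-ylidene)propanoyl]-(2S)-bornane-10,2-sultam, ring sp3 carbon of either configuration (formed in the flask) | CC1(C)[C@H]2CC[C@@]13CS(=O)(=O)N(C(=O)[C@H](C=C4C=C(OC)C(=O)C(OC)=C4)C5C=C(CCC(=O)OC)C=C(OC)C5=O)[C@H]3C2 | intermediate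
13 | N-[(2R)-2-[2-hydroxy-3-methoxy-5-(3-methoxy-3-oxopropyl)phenyl]-3-(3,5-dimethoxy-4-oxocyclohexa-2,5-dien-1-ylidene)propanoyl]-(2S)-bornane-10,2-sultam (formed in the flask) | CC1(C)[C@H]2CC[C@@]13CS(=O)(=O)N(C(=O)[C@H](C=C4C=C(OC)C(=O)C(OC)=C4)c5cc(CCC(=O)OC)cc(OC)c5O)[C@H]3C2 | intermediate
14 | methyl 3-[(2S,3S)-3-{[(2S)-bornane-10,2-sultam-N-yl]carbonyl}-2-(4-hydroxy-3,5-dimethoxyphenyl)-7-methoxy-2,3-dihydro-1-benzofuran-5-yl]propanoate | CC1(C)[C@H]2CC[C@@]13CS(=O)(=O)N(C(=O)[C@H]4c5cc(CCC(=O)OC)cc(OC)c5O[C@@H]4c6cc(OC)c(O)c(OC)c6)[C@H]3C2 | intermediate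
15 | methyl 3-[(2S,3S)-3-formyl-2-(4-hydroxy-3,5-dimethoxyphenyl)-7-methoxy-2,3-dihydro-1-benzofuran-5-yl]propanoate (formed in the flask) | COC(=O)CCc1cc(OC)c2c(c1)[C@H](C=O)[C@@H](c1cc(OC)c(O)c(OC)c1)O2 | intermediate
16 | methyl 3-[(2S,3R)-2-(4-hydroxy-3,5-dimethoxyphenyl)-3-(hydroxymethyl)-7-methoxy-2,3-dihydro-1-benzofuran-5-yl]propanoate | COC(=O)CCc1cc(OC)c2c(c1)[C@H](CO)[C@@H](c1cc(OC)c(O)c(OC)c1)O2 | target

**Summary**

Total step count: 5. Longest linear sequence: 5 steps (1 to 16); 4 and 9 enter as purchased materials.

Steps most likely to fail: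

Step 4. The radical–radical C–C bond formation may show poor facial discrimination, because the sultam sits three bonds from the bond being made. Radical 10 may also be diverted into 8–8 homo-coupling or C–O (8–O–4) coupling. The fallback sets out from 9 and runs the coupling at the alcohol oxidation level without an auxiliary. 9 and (E)-sinapyl alcohol F1 (purchased), with horseradish peroxidase and H2O2 in acetone/buffer, should give the trans-dihydrobenzofuran directly as the racemate, that is 16 together with its (2R,3S)-enantiomer F2. Preparative HPLC on a cellulose tris(3,5-dimethylphenylcarbamate) phase then removes F2, and the route is rejoined at 16. Stereocontrol moves from an auxiliary to a separation, and steps 1 to 3 and 5 fall away.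

Step 5. Chemoselectivity may be lost, with the methyl ester reduced along with the imide, or the lithium phenoxide may open the p-hydroxybenzyl aryl ether. The fallback sets out from 8 and runs the key step with 3-(4-hydroxy-3-methoxyphenyl)propanoic acid F3 (purchased) in place of 9, under the conditions of step 4, to give the carboxylic acid analogue of 14, methyl-free acid F4. LiBH4 in THF then reduces only the imide, the lithium carboxylate being inert to it, and should give the hydroxy acid F5. Me3SiCHN2 in toluene/MeOH at 0 °C methylates the carboxylic acid faster than the phenol and rejoins the route at 16.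

Step 2. Acetyl transfer from the aryl acetate to the sultam anion may compete with N-acylation by the acid chloride, and the electron-rich cinnamoyl chloride may hydrolyse or oligomerise. The fallback sets out from 4 and builds the enoyl group by olefination instead of acylation. 4 (NaH, then chloroacetyl chloride, THF) gives N-(chloroacetyl)-(2S)-bornane-10,2-sultam F6. An Arbuzov reaction with P(OEt)3 gives the phosphonate F7. A Horner–Wadsworth–Emmons reaction (LiCl, iPr2NEt, MeCN) with 4-acetoxy-3,5-dimethoxybenzaldehyde F8 (purchased) should give the E-enoyl sultam and rejoin the route at 7.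

**Further compounds**

F1 | step 4 | (E)-sinapyl alcohol, (E)-4-(3-hydroxyprop-1-enyl)-2,6-dimethoxyphenol | OC/C=C/c1cc(OC)c(O)c(OC)c1
F2 | step 4 | methyl 3-[(2R,3S)-2-(4-hydroxy-3,5-dimethoxyphenyl)-3-(hydroxymethyl)-7-methoxy-2,3-dihydro-1-benzofuran-5-yl]propanoate (enantiomer of 16) | COC(=O)CCc1cc(OC)c2c(c1)[C@@H](CO)[C@H](c1cc(OC)c(O)c(OC)c1)O2
F3 | step 5 | 3-(4-hydroxy-3-methoxyphenyl)propanoic acid (dihydroferulic acid) | OC(=O)CCc1ccc(O)c(OC)c1
F4 | step 5 | 3-[(2S,3S)-3-{[(2S)-bornane-10,2-sultam-N-yl]carbonyl}-2-(4-hydroxy-3,5-dimethoxyphenyl)-7-methoxy-2,3-dihydro-1-benzofuran-5-yl]propanoic acid | CC1(C)[C@H]2CC[C@@]13CS(=O)(=O)N(C(=O)[C@H]4c5cc(CCC(=O)O)cc(OC)c5O[C@@H]4c6cc(OC)c(O)c(OC)c6)[C@H]3C2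
F5 | step 5 | 3-[(2S,3R)-2-(4-hydroxy-3,5-dimethoxyphenyl)-3-(hydroxymethyl)-7-methoxy-2,3-dihydro-1-benzofuran-5-yl]propanoic acid | OC(=O)CCc1cc(OC)c2c(c1)[C@H](CO)[C@@H](c1cc(OC)c(O)c(OC)c1)O2
F6 | step 2 | N-(chloroacetyl)-(2S)-bornane-10,2-sultam | CC1(C)[C@H]2CC[C@@]13CS(=O)(=O)N(C(=O)CCl)[C@H]3C2
F7 | step 2 | N-[(diethoxyphosphoryl)acetyl]-(2S)-bornane-10,2-sultam | CC1(C)[C@H]2CC[C@@]13CS(=O)(=O)N(C(=O)CP(=O)(OCC)OCC)[C@H]3C2
F8 | step 2 | 4-acetoxy-3,5-dimethoxybenzaldehyde | CC(=O)Oc1c(OC)cc(C=O)cc1OC
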